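## Retrosynthetic overview
1. Bisoflavolin H ⇒ its tetramethyl ether. All four ArO–Me bonds are cleaved in the last step.
2. Tetramethyl ether ⇒ Ullmann C–O disconnection between C8 of the genistein unit and O4' of the chlorodaidzein unit. This gives an 8-iodoisoflavone and a 4'-phenol.
3. 8-Iodide ⇒ genistein, by permethylation and then C8-selective iodination. All three rings of this unit are bought.
4. 4'-Phenol ⇒ 8-chlorodaidzein (7-O-selective methylation) ⇒ 2-chlororesorcinol + 4-hydroxyphenylacetic acid + one carbon from DMF.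
5. Ring order: the only ring built is pyranone ring C of the chlorinated unit (step 1). The other five rings come with the starting materials, and the ether bridge joins the halves in step 5.

Assumption: the target SMILES holds no stereocentre and the diaryl ether rotates freely, so the compound is achiral and only its constitution has to be made.

## Route

Step 1
Reactants: 1 2-chlorobenzene-1,3-diol (2-chlororesorcinol); 2 4-hydroxyphenylacetic acid
Product: 5 8-chloro-7-hydroxy-3-(4-hydroxyphenyl)-4H-chromen-4-one (8-chlorodaidzein), via deoxybenzoin 3 (not isolated), via enaminone 4 (not isolated)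
Conditions: BF3·OEt2 (solvent), 85 °C, 2 h; then DMF, MsCl, 10 → 70 °C, 2 h; aq NaOAc work-up
Reagents that add atoms: N,N-dimethylformamide, CN(C)C=O
Why: BF3-promoted Friedel–Crafts acylation can only strike C4 of the symmetric 2-chlororesorcinol, and the Vilsmeier-type iminium salt from DMF and MsCl then formylates the activated CH2 so that the ortho-OH closes the pyranone with loss of Me2NH (deoxybenzoin route to isoflavones), with no stereocentre formed.

Step 2
Reactants: 5 8-chlorodaidzein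
Product: 6 8-chloro-3-(4-hydroxyphenyl)-7-methoxy-4H-chromen-4-one
Conditions: MeI (1.05 equiv), K2CO3 (1.0 equiv), DMF, 0 °C → rt, 12 h
Reagents that add atoms: iodomethane, CI
Why: Williamson etherification under acidity control, because one equivalent of base ionises only the 7-OH (a vinylogous carboxylic acid, acidified further by the ortho chlorine and about three pKa units below the 4'-OH), so O7 is capped and the 4'-phenol stays free, with no stereocentre formed.

Step 3
Reactants: 7 genistein (5,7-dihydroxy-3-(4-hydroxyphenyl)-4H-chromen-4-one)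
Product: 8 5,7-dimethoxy-3-(4-methoxyphenyl)-4H-chromen-4-one
Conditions: Me2SO4 (5 equiv), K2CO3 (6 equiv), acetone, reflux, 24 h
Reagents that add atoms: dimethyl sulfate, COS(=O)(=O)OC
Why: Exhaustive Williamson O-methylation, in which an excess of the hard electrophile at reflux also alkylates the hydrogen-bonded 5-OH and favours O- over C-methylation of ring A, with no stereocentre formed.

Step 4
Reactants: 8 5,7-dimethoxy-3-(4-methoxyphenyl)-4H-chromen-4-one
Product: 9 8-iodo-5,7-dimethoxy-3-(4-methoxyphenyl)-4H-chromen-4-one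
Conditions: NIS (1.1 equiv), TFA (0.3 equiv), MeCN, 0 °C → rt, dark, 6 h
Reagents that add atoms: N-iodosuccinimide, O=C1CCC(=O)N1I
Why: Electrophilic aromatic iodination (SEAr), in which the trioxygenated ring A far outruns the anisyl ring B and, with O5 alkylated, attack goes to C8 (next to one OMe and the tied-back ring oxygen) and not to C6 (wedged between two OMe groups), with no stereocentre formed.

Step 5
Reactants: 6 8-chloro-3-(4-hydroxyphenyl)-7-methoxy-4H-chromen-4-one (1.2 equiv); 9 8-iodo-5,7-dimethoxy-3-(4-methoxyphenyl)-4H-chromen-4-one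
Product: 10 8-chloro-3-(4-{[5,7-dimethoxy-3-(4-methoxyphenyl)-4-oxo-4H-chromen-8-yl]oxy}phenyl)-7-methoxy-4H-chromen-4-one
Conditions: CuI (20 mol %), picolinic acid (40 mol %), K3PO4 (2 equiv), 4 Å MS, DMSO, 90 °C, Ar, 24 h
Reagents that add atoms: none
Why: Ullmann-type diaryl ether coupling, in which the picolinate-ligated monovalent copper phenoxide of the unhindered 4'-OH inserts into the weak C8–I bond while the aryl chloride stays inert, the ligand being one that tolerates ortho,ortho'-disubstituted iodides and the dry mild base sparing both pyranones, with no stereocentre formed.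

Step 6
Reactants: 10 tetramethyl ether
Product: 12 bisoflavolin H, via tetrakis(dibromoboryl) ether 11 (not isolated)
Conditions: BBr3 (12 equiv), CH2Cl2, −78 °C → rt, 24 h; then ice-water
Reagents that add atoms: none
Why: Lewis-acid aryl methyl ether cleavage, in which bromide attacks only the sp3 methyl carbons of the boron-activated ethers, so the diaryl ether, the C–Cl bond and both pyranones survive and water then frees the four phenols, with no stereocentre formed or present.

## Compound list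
1 | 2-chlorobenzene-1,3-diol (2-chlororesorcinol) | Oc1cccc(O)c1Cl | starting material
2 | 4-hydroxyphenylacetic acid | OC(=O)Cc1ccc(O)cc1 | starting material
3 | 1-(3-chloro-2,4-dihydroxyphenyl)-2-(4-hydroxyphenyl)ethan-1-one, drawn free of boron | O=C(Cc1ccc(O)cc1)c1ccc(O)c(Cl)c1O | intermediate
4 | (E)-1-(3-chloro-2,4-dihydroxyphenyl)-3-(dimethylamino)-2-(4-hydroxyphenyl)prop-2-en-1-one, geometry of no consequence | CN(C)/C=C(/C(=O)c1ccc(O)c(Cl)c1O)c1ccc(O)cc1 | intermediate
5 | 8-chloro-7-hydroxy-3-(4-hydroxyphenyl)-4H-chromen-4-one (8-chlorodaidzein) | O=c1c(-c2ccc(O)cc2)coc2c(Cl)c(O)ccc12 | intermediate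
6 | 8-chloro-3-(4-hydroxyphenyl)-7-methoxy-4H-chromen-4-one | O=c1c(-c2ccc(O)cc2)coc2c(Cl)c(OC)ccc12 | intermediate
7 | genistein, 5,7-dihydroxy-3-(4-hydroxyphenyl)-4H-chromen-4-one | O=c1c(-c2ccc(O)cc2)coc2cc(O)cc(O)c12 | starting material
8 | 5,7-dimethoxy-3-(4-methoxyphenyl)-4H-chromen-4-one | O=c1c(-c2ccc(OC)cc2)coc2cc(OC)cc(OC)c12 | intermediate
9 | 8-iodo-5,7-dimethoxy-3-(4-methoxyphenyl)-4H-chromen-4-one | O=c1c(-c2ccc(OC)cc2)coc2c(I)c(OC)cc(OC)c12 | intermediate
10 | 8-chloro-3-(4-{[5,7-dimethoxy-3-(4-methoxyphenyl)-4-oxo-4H-chromen-8-yl]oxy}phenyl)-7-methoxy-4H-chromen-4-one | O=c1c(-c2ccc(Oc3c(OC)cc(OC)c4c(=O)c(-c5ccc(OC)cc5)coc34)cc2)coc2c(Cl)c(OC)ccc12 | intermediate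
11 | tetrakis(dibromoboryl) ether of 12, drawn in its simplest form with each phenol oxygen carrying BBr2 | O=c1c(-c2ccc(Oc3c(OB(Br)Br)cc(OB(Br)Br)c4c(=O)c(-c5ccc(OB(Br)Br)cc5)coc34)cc2)coc2c(Cl)c(OB(Br)Br)ccc12 | intermediate
12 | bisoflavolin H, 8-chloro-3-(4-{[5,7-dihydroxy-3-(4-hydroxyphenyl)-4-oxo-4H-chromen-8-yl]oxy}phenyl)-7-hydroxy-4H-chromen-4-one | O=c1c(-c2ccc(Oc3c(O)cc(O)c4c(=O)c(-c5ccc(O)cc5)coc34)cc2)coc2c(Cl)c(O)ccc12 | target

## Step count and risks
Total step count: 6. Longest linear sequence: 4 (steps 1, 2, 5, 6 or steps 3, 4, 5, 6).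

**Risk A, step 4.** Iodine may go to C6 or C3' instead of C8. The C8 product is confirmed if H6 shows NOE contacts to both the 5-OMe and the 7-OMe. The fallback sets out from 8 and comes back at 9. It locks the position by opening the pyranone, iodinating next to the freed phenol and closing the ring again.
- KOH in aqueous EtOH at reflux adds to C2 of 8 and expels formate. This gives 1-(2-hydroxy-4,6-dimethoxyphenyl)-2-(4-methoxyphenyl)ethan-1-one F1.
- I2/HIO3 in aqueous EtOH iodinates ortho to the only free, chelated OH. This gives 1-(2-hydroxy-3-iodo-4,6-dimethoxyphenyl)-2-(4-methoxyphenyl)ethan-1-one F2.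
- DMF dimethyl acetal in toluene at 90 °C forms (E)-3-(dimethylamino)-1-(2-hydroxy-3-iodo-4,6-dimethoxyphenyl)-2-(4-methoxyphenyl)prop-2-en-1-one F3.
- F3 closes in the same pot through that one OH, so the iodine can only end up at C8 of 9.

**Risk B, step 5.** The iodide is electron-rich and ortho,ortho'-disubstituted, so it may only deiodinate. The fallback sets out from 9 and 6 and comes back at 10. It reverses the polarity to a Chan–Lam coupling, so that the hindered partner is the phenol and the aryl donor is unhindered.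
- Compound 9 is borylated (PdCl2(dppf), B2pin2, KOAc, dioxane, 90 °C). This gives 5,7-dimethoxy-3-(4-methoxyphenyl)-8-(4,4,5,5-tetramethyl-1,3,2-dioxaborolan-2-yl)-4H-chromen-4-one F4.
- F4 is oxidised with NaBO3·4H2O in THF/water at rt to 8-hydroxy-5,7-dimethoxy-3-(4-methoxyphenyl)-4H-chromen-4-one F5.
- Compound 6 is converted with Tf2O/pyridine into 4-(8-chloro-7-methoxy-4-oxo-4H-chromen-3-yl)phenyl trifluoromethanesulfonate F6.
- F6 is borylated under the same conditions, with the aryl chloride untouched. This gives 8-chloro-7-methoxy-3-[4-(4,4,5,5-tetramethyl-1,3,2-dioxaborolan-2-yl)phenyl]-4H-chromen-4-one F7.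
- F5 and F7 are joined with Cu(OAc)2, pyridine, B(OH)3, 4 Å MS, MeCN, O2, 60 °C to give 10.

**Risk C, step 6.** The two 7-OMe groups may cleave incompletely. Acid-induced ring opening and re-closure of Wessely–Moser type could also move the aryloxy group from C8 to C6. The fallback sets out from 7 and 5 and comes back at 12. It changes the protecting-group plan from methyl to methoxymethyl (MOM), so the last step needs only dilute acid.
- Compound 7 with NaH and MOMCl in DMF gives 5,7-bis(methoxymethoxy)-3-[4-(methoxymethoxy)phenyl]-4H-chromen-4-one F8.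
- NIS in DMF at rt, without acid, gives 8-iodo-5,7-bis(methoxymethoxy)-3-[4-(methoxymethoxy)phenyl]-4H-chromen-4-one F9.
- Compound 5 with MOMCl (1.05 equiv) and iPr2NEt in DMF gives 8-chloro-3-(4-hydroxyphenyl)-7-(methoxymethoxy)-4H-chromen-4-one F10.
- The CuI/picolinic acid/K3PO4 coupling of F9 and F10 gives 8-chloro-3-[4-({5,7-bis(methoxymethoxy)-3-[4-(methoxymethoxy)phenyl]-4-oxo-4H-chromen-8-yl}oxy)phenyl]-7-(methoxymethoxy)-4H-chromen-4-one F11.
- 3 M HCl in MeOH at 50 °C converts F11 into 12.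

## Further compounds
F1 | step 4 | 1-(2-hydroxy-4,6-dimethoxyphenyl)-2-(4-methoxyphenyl)ethan-1-one | O=C(Cc1ccc(OC)cc1)c1c(O)cc(OC)cc1OC
F2 | step 4 | 1-(2-hydroxy-3-iodo-4,6-dimethoxyphenyl)-2-(4-methoxyphenyl)ethan-1-one | O=C(Cc1ccc(OC)cc1)c1c(O)c(I)c(OC)cc1OC
F3 | step 4 | (E)-3-(dimethylamino)-1-(2-hydroxy-3-iodo-4,6-dimethoxyphenyl)-2-(4-methoxyphenyl)prop-2-en-1-one | CN(C)/C=C(/C(=O)c1c(O)c(I)c(OC)cc1OC)c1ccc(OC)cc1
F4 | step 5 | 5,7-dimethoxy-3-(4-methoxyphenyl)-8-(4,4,5,5-tetramethyl-1,3,2-dioxaborolan-2-yl)-4H-chromen-4-one | O=c1c(-c2ccc(OC)cc2)coc2c(B3OC(C)(C)C(C)(C)O3)c(OC)cc(OC)c12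
F5 | step 5 | 8-hydroxy-5,7-dimethoxy-3-(4-methoxyphenyl)-4H-chromen-4-one | O=c1c(-c2ccc(OC)cc2)coc2c(O)c(OC)cc(OC)c12
F6 | step 5 | 4-(8-chloro-7-methoxy-4-oxo-4H-chromen-3-yl)phenyl trifluoromethanesulfonate | O=c1c(-c2ccc(OS(=O)(=O)C(F)(F)F)cc2)coc2c(Cl)c(OC)ccc12
F7 | step 5 | 8-chloro-7-methoxy-3-[4-(4,4,5,5-tetramethyl-1,3,2-dioxaborolan-2-yl)phenyl]-4H-chromen-4-one | O=c1c(-c2ccc(B3OC(C)(C)C(C)(C)O3)cc2)coc2c(Cl)c(OC)ccc12
F8 | step 6 | 5,7-bis(methoxymethoxy)-3-[4-(methoxymethoxy)phenyl]-4H-chromen-4-one | O=c1c(-c2ccc(OCOC)cc2)coc2cc(OCOC)cc(OCOC)c12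
F9 | step 6 | 8-iodo-5,7-bis(methoxymethoxy)-3-[4-(methoxymethoxy)phenyl]-4H-chromen-4-one | O=c1c(-c2ccc(OCOC)cc2)coc2c(I)c(OCOC)cc(OCOC)c12
F10 | step 6 | 8-chloro-3-(4-hydroxyphenyl)-7-(methoxymethoxy)-4H-chromen-4-one | O=c1c(-c2ccc(O)cc2)coc2c(Cl)c(OCOC)ccc12
F11 | step 6 | 8-chloro-3-[4-({5,7-bis(methoxymethoxy)-3-[4-(methoxymethoxy)phenyl]-4-oxo-4H-chromen-8-yl}oxy)phenyl]-7-(methoxymethoxy)-4H-chromen-4-one | O=c1c(-c2ccc(Oc3c(OCOC)cc(OCOC)c4c(=O)c(-c5ccc(OCOC)cc5)coc34)cc2)coc2c(Cl)c(OCOC)ccc12
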